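The target is cut at both bonds of its single benzylic CH2, the carbon that links the lactam nitrogen to arene carbon C1, which sits para to the C4 hydroxyl of the catechol ring. A three-component amidoalkylation joins a catechol, formaldehyde and pyrrolidin-2-one in one operation, making the aryl C1–CH2 bond and the CH2–N bond together without closing a ring. The arene partner is 3,6-dibromobenzene-1,2-diol with both hydroxyls free; its mirror plane makes the two open ring carbons identical, each para to one hydroxyl, so the site of attack is not in question. The diol comes from veratrole by double ortho-lithiation/bromination and demethylation, and one electrophilic bromination at the last free ring position finishes the target.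

Key step: step 3

Remark: paraformaldehyde is written as its monomer unit, and 3,6-dibromobenzene-1,2-diol is taken as not purchasable, so it is made from veratrole.

Step 1
Reactants: 1 veratrole (1,2-dimethoxybenzene)
Product: 3 1,4-dibromo-2,3-dimethoxybenzene, via 3,6-dilithioveratrole 2 (not isolated)
Conditions: n-BuLi (3 equiv), TMEDA (3 equiv), hexane/Et2O, rt to 35 °C; then cannulated into BrCl2C–CCl2Br (3 equiv), THF, −78 °C to rt
Reagents that add atoms: 1,2-dibromo-1,1,2,2-tetrachloroethane, BrC(Cl)(Cl)C(Cl)(Cl)Br
Why: Each methoxy group directs n-BuLi/TMEDA to its free ortho position (directed ortho-metalation, carried out twice), and the dilithio species is brominated by halogen–metal exchange with the polyhaloethane, which collapses to tetrachloroethene and LiBr.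

Step 2
Reactants: 3 1,4-dibromo-2,3-dimethoxybenzene
Product: 5 3,6-dibromobenzene-1,2-diol, via 2,4,7-tribromo-1,3,2-benzodioxaborole 4 (not isolated)
Conditions: BBr3 (2.5 equiv), CH2Cl2, −78 °C to rt; then H2O, 0 °C
Reagents that add atoms: none
Why: BBr3 coordinates the ether oxygens and bromide cleaves both O–CH3 bonds by SN2 attack (Lewis-acid ether cleavage) while the aryl bromides stay untouched, and water then hydrolyses the cyclic bromoborate 4 to the free diol.

Step 3
Reactants: 5 3,6-dibromobenzene-1,2-diol; 6 paraformaldehyde; 7 pyrrolidin-2-one
Product: 10 1-(2,5-dibromo-3,4-dihydroxybenzyl)pyrrolidin-2-one, via 1-(hydroxymethyl)pyrrolidin-2-one 8 (not isolated), via N-acyliminium ion 9 (not isolated)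
Conditions: 6 and 7 (1 equiv each), AcOH, cat. MeSO3H, 50 °C; then 5 (1.5 equiv), MeSO3H, 0 °C to rt
Reagents that add atoms: none
Why: Lactam 7 and formaldehyde 6 condense to the N-hydroxymethyl lactam 8, which the strong acid ionises to the N-acyliminium ion 9; this small primary electrophile attacks C4 of diol 5 (para to the C1 hydroxyl, next to the C3 bromine) and loss of a proton restores the arene, so the formaldehyde carbon ends up bonded to both N and the ring, with water as the only by-product. The closest known reaction type is the Tscherniak-Einhorn amidoalkylation of phenols, here run in its three-component form. No ring is closed and no stereocentre is formed. Two selectivities are needed, the site of attack and a single substitution: the mirror plane of 5 makes its two CH positions identical and every other ring carbon carries OH or Br, so only one constitution can form. A second attack is held back by using 5 in excess (the surplus is recovered) and by the medium, in which the lactam arm of 10 is O-protonated and deactivates the neighbouring CH. The hydroxyls are left free because, unlike the methoxy groups of 3 that are twisted by their two ortho neighbours, they stay in the ring plane and give full para activation.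

Step 4
Reactants: 10 1-(2,5-dibromo-3,4-dihydroxybenzyl)pyrrolidin-2-one
Product: 11 1-(2,3,6-tribromo-4,5-dihydroxybenzyl)pyrrolidin-2-one
Conditions: Br2 (1.05 equiv), AcOH, rt; aq. NaHSO3 work-up
Reagents that add atoms: bromine, BrBr
Why: Electrophilic aromatic bromination can only enter C6, the one ring carbon still bearing hydrogen, which is para to the C3 hydroxyl and ortho to the benzylic carbon, and the lactam and the benzylic C–N bond should be stable to Br2 in AcOH at room temperature.

Compound list (no compound in the route has a stereocentre)

1 | veratrole (1,2-dimethoxybenzene) | COc1ccccc1OC | starting material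
2 | 3,6-dilithio-1,2-dimethoxybenzene (3,6-dilithioveratrole) | [Li]c1ccc([Li])c(OC)c1OC | intermediate
3 | 1,4-dibromo-2,3-dimethoxybenzene (3,6-dibromoveratrole) | COc1c(Br)ccc(Br)c1OC | intermediate
4 | 2,4,7-tribromo-1,3,2-benzodioxaborole (cyclic bromoborate of the diol) | BrB1Oc2c(Br)ccc(Br)c2O1 | intermediate
5 | 3,6-dibromobenzene-1,2-diol (3,6-dibromocatechol) | Oc1c(Br)ccc(Br)c1O | intermediate
6 | paraformaldehyde (formaldehyde unit) | C=O | starting material
7 | pyrrolidin-2-one | O=C1CCCN1 | starting material
8 | 1-(hydroxymethyl)pyrrolidin-2-one | O=C1CCCN1CO | intermediate
9 | 1-methylidene-2-oxopyrrolidin-1-ium methanesulfonate (N-acyliminium ion) | C=[N+]1CCCC1=O.CS(=O)(=O)[O-] | intermediate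
10 | 1-(2,5-dibromo-3,4-dihydroxybenzyl)pyrrolidin-2-one | O=C1CCCN1Cc1cc(Br)c(O)c(O)c1Br | intermediate
11 | 1-(2,3,6-tribromo-4,5-dihydroxybenzyl)pyrrolidin-2-one | O=C1CCCN1Cc1c(Br)c(O)c(O)c(Br)c1Br | target

Total step count: 4. Longest linear sequence: 4 steps (veratrole 1 to target 11); formaldehyde 6 and lactam 7 enter in step 3.

Steps most likely to fail

Step 3 (key step). What may go wrong is over-alkylation at the second para-activated CH, together with acid-catalysed condensation of formaldehyde with two arene molecules, both of which use up diol 5. The fallback sets out from 3 and comes back at 10, and builds the benzyl lactam stepwise. Rieche formylation of 3 (Cl2CHOMe, TiCl4, CH2Cl2, 0 °C) should place the aldehyde para to a methoxy group and give 2,5-dibromo-3,4-dimethoxybenzaldehyde F1. Reductive amination with methyl 4-aminobutanoate hydrochloride (Et3N, NaBH(OAc)3, 1,2-dichloroethane) should give methyl 4-[(2,5-dibromo-3,4-dimethoxybenzyl)amino]butanoate F2, which on warming in toluene should close to 1-(2,5-dibromo-3,4-dimethoxybenzyl)pyrrolidin-2-one F3 with loss of methanol. Demethylation with BBr3 in CH2Cl2 then gives 10, and step 4 follows as planned.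

Step 1. What may go wrong is incomplete second deprotonation, together with lithium–bromine exchange during the quench between aryllithium still present and aryl bromide already formed, which scrambles the halogen pattern. The fallback sets out from 1 and comes back at 3, and never lets an aryllithium meet an aryl bromide. One mono-lithiation/silylation cycle (n-BuLi, TMEDA, then Me3SiCl) should give (2,3-dimethoxyphenyl)trimethylsilane F4, and a second identical cycle at the other methoxy-ortho position should give 2,3-dimethoxy-1,4-bis(trimethylsilyl)benzene F5. Double ipso-bromodesilylation of F5 with Br2 (2 equiv, CH2Cl2, 0 °C), which is far faster than substitution of ring hydrogen, should then give 3.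

Step 4. What may go wrong is ipso attack of bromine at C1, which is also para to a hydroxyl, with expulsion of the lactam-methyl arm, or oxidation of the catechol to its ortho-quinone. The fallback sets out from 5 and comes back at 11, and reverses the order so that the lactam arm never meets bromine. Bromination of 5 with one equivalent of Br2 in AcOH should stop cleanly at 3,4,6-tribromobenzene-1,2-diol F6, because the first bromine deactivates the second site. F6 is then taken through the amidoalkylation of step 3 with 6 and 7 (via 8 and 9; MeSO3H as solvent, rt to 40 °C) at its only open position, which is para to a hydroxyl, and this gives 11 directly.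

Further compounds

F1 | step 3 | 2,5-dibromo-3,4-dimethoxybenzaldehyde | O=Cc1cc(Br)c(OC)c(OC)c1Br
F2 | step 3 | methyl 4-[(2,5-dibromo-3,4-dimethoxybenzyl)amino]butanoate | COC(=O)CCCNCc1cc(Br)c(OC)c(OC)c1Br
F3 | step 3 | 1-(2,5-dibromo-3,4-dimethoxybenzyl)pyrrolidin-2-one | O=C1CCCN1Cc1cc(Br)c(OC)c(OC)c1Br
F4 | step 1 | (2,3-dimethoxyphenyl)trimethylsilane | COc1cccc([Si](C)(C)C)c1OC
F5 | step 1 | 2,3-dimethoxy-1,4-bis(trimethylsilyl)benzene | COc1c([Si](C)(C)C)ccc([Si](C)(C)C)c1OC
F6 | step 4 | 3,4,6-tribromobenzene-1,2-diol | Oc1c(O)c(Br)c(Br)cc1Br
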